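**Plan**

1. Locants (C-n) used below: pyrrolidinone N-4, C-3, C-2 (bearing the methyl C-1), C-25 (C=O), C-20; piperidine N-4, C-5, C-6, C-22, C-21, C-20; cycloheptane C-6, C-7, C-8, C-9, C-13, C-14, C-22; cyclopentene C-9 to C-13 with C-12=C-13; lactone C-14, C-15, C-16, C-17, O-18, C-19; cyclopentane C-14, C-19, C-20, C-21, C-22; C-23 is the CH2OH carbon on C-22.
2. Enabling feature: the cycloheptane shares the C-6–C-22 edge with the piperidine and the C-14–C-22 edge with the cyclopentane, and C-14 stands next to the carbinol carbon C-19. A temporary C-7–C-14 bond turns the arc C-7/C-8/C-9/C-13/C-14 into a cyclopentene whose alkene can add across a C-6=C-22 tetrahydropyridine alkene; C-19, as a ketone, is tether, chromophore and later the trigger that re-opens the four-membered ring to the seven-membered one.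
3. Retrosynthetic cuts, in order: lactone C-17–O-18 and the C-19 carbinol (aldol/lactonisation); C-14–C-15 (Michael); re-formation of C-7–C-14; C-6–C-7 and C-14–C-22 together ([2+2]); C-14–C-19 (Nozaki–Hiyama–Kishi) to an indolizidine aldehyde and a bicyclic dienyl triflate; C-6=C-22 (ring-closing metathesis), C-20–C-21 (allylic alkylation), C-20–C-25 (Dieckmann); in the triflate C-12=C-13 (aldol condensation) and C-9–C-10 (conjugate addition).
4. Forward ring order: pyrrolidinone, then tetrahydropyridine; separately the cyclopentene-fused cyclopentenyl triflate; fragment union; cyclopentane and cyclobutane in one photochemical step; cycloheptane by reductive opening of the cyclobutane; C-15 to C-17 arm; lactone last.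
5. Stereochemistry: C-20 from a Pd-catalysed asymmetric allylic alkylation and C-9 from a Cu-catalysed asymmetric conjugate addition (both catalyst controlled); C-22 and C-6 relayed from C-20 in the photocycloaddition; C-14 by exo-face Michael addition on the cage; C-19 by a reversible aldol that only the lactone-forming epimer leaves; C-2 by equilibration.
6. Helpers and their removal: temporary C-7–C-14 bond (cleaved in step 17); C-19 at the ketone level (steps 15 to 19); C-25 masked as a silyl ether (steps 8 to 20); N-4 protonated during irradiation; C-23 silyl ether (step 22).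

Key step: step 16

Assumption: C-2 is α to the C-25 ketone and epimerisable, so the natural configuration is taken to be the thermodynamically preferred one; C-2 and the masked C-25 carbinol are carried as epimer mixtures from step 8 and fixed in steps 20 and 21.

**Route**

Step 1
Reactants: 1 prop-2-en-1-amine (allylamine); 2 methyl 2-methylprop-2-enoate (methyl methacrylate)
Product: 3 methyl 2-methyl-3-(prop-2-en-1-ylamino)propanoate (racemic)
Conditions: 1 (3 equiv), MeOH, 50 °C
Reagents that add atoms: none
Why: Aza-Michael addition of the primary amine to the methacrylate gives the β-amino ester, the excess of amine holding back double addition; the new centre (later C-2) is racemic and is not fixed until step 21.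

Step 2
Reactants: 3 methyl 2-methyl-3-(prop-2-en-1-ylamino)propanoate; 4 methyl bromoacetate
Product: 5 methyl 3-[(2-methoxy-2-oxoethyl)(prop-2-en-1-yl)amino]-2-methylpropanoate (racemic)
Conditions: K2CO3, MeCN, 23 °C
Reagents that add atoms: none
Why: SN2 N-alkylation of the secondary amine by the α-bromo ester installs the glycinate arm that becomes C-20 and C-19.

Step 3
Reactants: 5 methyl 3-[(2-methoxy-2-oxoethyl)(prop-2-en-1-yl)amino]-2-methylpropanoate
Product: 6 methyl 4-methyl-3-oxo-1-(prop-2-en-1-yl)pyrrolidine-2-carboxylate (racemic; both centres enolisable)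
Conditions: NaOMe (1.5 equiv), toluene/MeOH, 80 °C; then AcOH
Reagents that add atoms: none
Why: Dieckmann condensation under reversible alkoxide conditions: of the two possible β-keto esters only the 3-oxo-2-carboxylate can be held as a stabilised enolate (the regioisomer would have a quaternary carbon between its carbonyl groups), so the equilibrium should drain to 6.

Step 4
Reactants: 7 2-methylidenepropane-1,3-diol
Product: 8 2-({[tert-butyl(diphenyl)silyl]oxy}methyl)prop-2-en-1-ol
Conditions: NaH (1.0 equiv), THF, 0 °C; then t-BuPh2SiCl (1.0 equiv)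
Reagents that add atoms: tert-butyl(chloro)diphenylsilane, CC(C)(C)[Si](Cl)(c1ccccc1)c1ccccc1
Why: Monosilylation of the symmetrical diol through its monosodium alkoxide (O-silylation) protects the future C-23 hydroxyl with a group that lasts to the final step.

Step 5
Reactants: 8 2-({[tert-butyl(diphenyl)silyl]oxy}methyl)prop-2-en-1-ol
Product: 9 2-({[tert-butyl(diphenyl)silyl]oxy}methyl)prop-2-en-1-yl methyl carbonate
Conditions: ClCO2Me, pyridine, CH2Cl2, 0 °C
Reagents that add atoms: methyl chloroformate, COC(Cl)=O
Why: O-Acylation of the allylic alcohol gives the allylic carbonate that ionises under palladium catalysis and releases its own base.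

Step 6
Reactants: 6 methyl 4-methyl-3-oxo-1-(prop-2-en-1-yl)pyrrolidine-2-carboxylate; 9 2-({[tert-butyl(diphenyl)silyl]oxy}methyl)prop-2-en-1-yl methyl carbonate
Product: 10 methyl (2R)-2-[2-({[tert-butyl(diphenyl)silyl]oxy}methyl)prop-2-en-1-yl]-4-methyl-3-oxo-1-(prop-2-en-1-yl)pyrrolidine-2-carboxylate (both C-4 epimers; pyrrolidine C-2 is C-20)
Conditions: Pd2(dba)3·CHCl3 (2.5 mol%), trans-N,N'-bis[2-(diphenylphosphino)benzoyl]cyclohexane-1,2-diamine (7.5 mol%), toluene, 0 °C
Reagents that add atoms: none
Why: Pd-catalysed asymmetric allylic alkylation of a cyclic β-keto ester: the carbonate ionises to a 2-substituted π-allyl complex with equivalent termini, the released methoxide forms the enolate, and the twofold-symmetric diphosphine pocket selects the enolate face so that the quaternary C-20 is set (R in 10; the ligand antipode is the one that gives this sense), while the enolisable methyl-bearing centre stays a mixture.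

Step 7
Reactants: 10 methyl (2R)-2-[2-({[tert-butyl(diphenyl)silyl]oxy}methyl)prop-2-en-1-yl]-4-methyl-3-oxo-1-(prop-2-en-1-yl)pyrrolidine-2-carboxylate
Product: 11 methyl (8aR)-7-({[tert-butyl(diphenyl)silyl]oxy}methyl)-2-methyl-1-oxo-2,3,5,8-tetrahydroindolizine-8a(1H)-carboxylate (both C-2 epimers)
Conditions: TsOH·H2O (1.05 equiv), second-generation Grubbs catalyst (5 mol%), CH2Cl2, 40 °C; aq. NaHCO3 work-up
Reagents that add atoms: none
Why: Ring-closing metathesis of the N-allyl group with the 1,1-disubstituted alkene closes the six-membered ring and places the trisubstituted C-6=C-22 alkene, the amine being protonated so that it does not bind the ruthenium carbene.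

Step 8
Reactants: 11 methyl (8aR)-7-({[tert-butyl(diphenyl)silyl]oxy}methyl)-2-methyl-1-oxo-2,3,5,8-tetrahydroindolizine-8a(1H)-carboxylate
Product: 12 methyl (8aR)-7-({[tert-butyl(diphenyl)silyl]oxy}methyl)-1-hydroxy-2-methyl-1,2,3,5,8,8a-hexahydroindolizine-8a-carboxylate (epimers at C-25 and C-2)
Conditions: NaBH4, MeOH, 0 °C
Reagents that add atoms: none
Why: Borohydride reduction of the ketone (ester untouched) masks C-25 at the alcohol level for the organometallic, photochemical and reductive steps ahead; its configuration and that of C-2 are immaterial because both are reset in steps 20 and 21.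

Step 9
Reactants: 12 methyl (8aR)-7-({[tert-butyl(diphenyl)silyl]oxy}methyl)-1-hydroxy-2-methyl-1,2,3,5,8,8a-hexahydroindolizine-8a-carboxylate
Product: 13 methyl (8aR)-7-({[tert-butyl(diphenyl)silyl]oxy}methyl)-2-methyl-1-[(triethylsilyl)oxy]-1,2,3,5,8,8a-hexahydroindolizine-8a-carboxylate (epimers at C-25 and C-2)
Conditions: Et3SiOTf, 2,6-lutidine, CH2Cl2, 0 °C
Reagents that add atoms: triethylsilyl trifluoromethanesulfonate, CC[Si](CC)(CC)OS(=O)(=O)C(F)(F)F
Why: Silylation of the hindered secondary alcohol with the silyl triflate gives an ether that can later be cleaved by acid in the presence of the tert-butyldiphenylsilyl ether.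

Step 10
Reactants: 13 methyl (8aR)-7-({[tert-butyl(diphenyl)silyl]oxy}methyl)-2-methyl-1-[(triethylsilyl)oxy]-1,2,3,5,8,8a-hexahydroindolizine-8a-carboxylate
Product: 14 (8aR)-7-({[tert-butyl(diphenyl)silyl]oxy}methyl)-2-methyl-1-[(triethylsilyl)oxy]-1,2,3,5,8,8a-hexahydroindolizine-8a-carbaldehyde (epimers at C-25 and C-2)
Conditions: i-Bu2AlH (1.5 equiv), toluene, −78 °C; aq. potassium sodium tartrate
Reagents that add atoms: none
Why: Partial reduction of the ester by the aluminium hydride at low temperature: the tetrahedral aluminium hemiacetal at the fully substituted, amine-flanked carbon should persist until work-up and release the non-enolisable aldehyde C-19.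

Step 11
Reactants: 15 cyclopent-2-en-1-one; 16 [2-(1,3-dioxan-2-yl)ethyl]magnesium bromide
Product: 17 (3R)-3-[2-(1,3-dioxan-2-yl)ethyl]cyclopentan-1-one
Conditions: CuBr·SMe2 (5 mol%), (R)-1-[(S)-2-(diphenylphosphino)ferrocenyl]ethyldicyclohexylphosphine (6 mol%), t-BuOMe (slow addition of 16), −78 °C; aq. NH4Cl
Reagents that add atoms: none
Why: Cu-catalysed asymmetric conjugate addition of the Grignard reagent to the cyclic enone, in which the ferrocenyl diphosphine–copper complex selects the enone face and sets C-9 (R; ligand antipode chosen accordingly).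

Step 12
Reactants: 17 (3R)-3-[2-(1,3-dioxan-2-yl)ethyl]cyclopentan-1-one
Product: 19 (3aR)-3,3a,4,5-tetrahydropentalen-1(2H)-one, via keto aldehyde 18 (not isolated)
Conditions: 2 M aq. HCl, THF, 65 °C
Reagents that add atoms: none
Why: Acid unmasks the aldehyde and promotes the intramolecular aldol condensation (cyclopentene annulation): only attack of the C-13 enol on the aldehyde gives a five-membered aldol that can dehydrate, which places the C-12=C-13 alkene, and the β-stereocentre C-9 is not enolisable.

Step 13
Reactants: 19 (3aR)-3,3a,4,5-tetrahydropentalen-1(2H)-one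
Product: 21 (3aR)-3,3a,4,5-tetrahydropentalen-1-yl trifluoromethanesulfonate, via lithium dienolate 20 (not isolated)
Conditions: LiN(i-Pr)2, THF, −78 °C; then PhNTf2, −78 to 0 °C
Reagents that add atoms: N-phenylbis(trifluoromethanesulfonimide), O=S(=O)(N(c1ccccc1)S(=O)(=O)C(F)(F)F)C(F)(F)F
Why: Kinetic deprotonation of the enone at the α′-carbon C-7 and O-triflation of the cross-conjugated enolate give the dienyl triflate that carries C-14 as an electrophilic alkenyl carbon.

Step 14
Reactants: 14 (8aR)-7-({[tert-butyl(diphenyl)silyl]oxy}methyl)-2-methyl-1-[(triethylsilyl)oxy]-1,2,3,5,8,8a-hexahydroindolizine-8a-carbaldehyde; 21 (3aR)-3,3a,4,5-tetrahydropentalen-1-yl trifluoromethanesulfonate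
Product: 22 C-19 allylic alcohol joining the indolizidine C-20 to the pentalenyl C-14 (both C-19 epimers; C-20 and C-9 unchanged)
Conditions: CrCl2 (4 equiv), NiCl2 (2 mol%), DMF, 23 °C
Reagents that add atoms: none
Why: Nozaki–Hiyama–Kishi coupling: nickel inserts into the alkenyl triflate, transmetalation gives an alkenylchromium species that adds chemoselectively to the hindered aldehyde in the presence of the amine and silyl ethers, forming C-14–C-19; the carbinol configuration is irrelevant because it is oxidised next.

Step 15
Reactants: 22 C-19 allylic alcohol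
Product: 23 C-19 dienone [(8aR)-indolizidin-8a-yl][(3aR)-3,3a,4,5-tetrahydropentalen-1-yl]methanone carrying the C-23 and C-25 silyl ethers
Conditions: Dess–Martin periodinane, NaHCO3, CH2Cl2, 0 to 23 °C
Reagents that add atoms: none
Why: Dess–Martin oxidation of the allylic alcohol gives the 2-acyl diene, i.e. the enone chromophore with the tetrahydropyridine alkene three atoms away from C-14.

Step 16
Reactants: 23 C-19 dienone
Product: 24 cyclobutane photoadduct (hexacyclic C-19 ketone; new bonds C-6–C-7 and C-14–C-22; temporary bond C-7–C-14)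
Conditions: hν (350 nm, Pyrex), CF3CO2H (1.1 equiv), degassed MeCN (0.005 M), 0 °C; then aq. NaHCO3
Reagents that add atoms: none
Why: Excitation of the 2-acyl diene (enone n,π* state, then intersystem crossing) gives a triplet that bonds first from C-14 to C-22 and then collapses the resulting 1,4-diradical between C-7 and C-6; the closest known reaction type is the intramolecular enone–alkene [2+2] photocycloaddition of 1-acylcycloalkenes tethered through the carbonyl group (1,6-dien-3-ones), which gives bicyclo[3.2.0]heptan-2-ones. The cyclopentanone ring (C-14, C-19, C-20, C-21, C-22) closes in the 5-exo sense of the rule of five and the cyclobutane (C-6, C-7, C-14, C-22) closes by 1,4-diradical recombination, and together they create the 6-azabicyclo[3.2.1]octane core of the target. C-22 and C-6 are set by C-20, because the acyl arm can reach the ring alkene only on the ring face on which it stands and the six-membered ring enforces a cis ring fusion; C-14 and C-7 are fixed by the cage as well but are temporary (both are erased in steps 17 and 18), and the enantiomer of the diene fragment is the one for which the addition runs on the diene face that carries H-9. The step needs straight and not crossed regiochemistry, which the three-atom tether C-19/C-20/C-21 should secure (five-membered against six-membered first ring), and it needs the C-12=C-13 alkene to stay out, which its s-trans lock in the pentalene and its distance from the tether should secure. Protonation of N-4 by CF3CO2H should suppress electron-transfer quenching and hydrogen abstraction next to the tertiary amine. The strain stored in the cyclobutane, which holds the piperidine in a boat, is what drives the cleavage of C-7–C-14 in step 17.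

Step 17
Reactants: 24 cyclobutane photoadduct
Product: 25 ring-expanded ketone (cycloheptane closed; C-7 now CH2; H on C-14 exo; C-12=C-13 retained)
Conditions: SmI2 (2.2 equiv), t-BuOH (3 equiv), THF, −78 to 0 °C
Reagents that add atoms: none
Why: SmI2-induced reductive fragmentation of an α-keto cyclobutane: the C-19 ketyl cleaves the strained C-7–C-14 bond, which is the bond at C-14 outside the cyclopentanone ring and aligned with the ketyl π-system (C-14–C-22 lies in its nodal plane), a second electron and t-BuOH turn C-7 into CH2, and the samarium dienolate is protonated at C-14 to give the cycloheptane; ring strain and the conjugated dienolate should let this outrun loss of N-4 from C-20.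

Step 18
Reactants: 25 ring-expanded ketone; 26 methyl prop-2-enoate (methyl acrylate)
Product: 27 Michael adduct (methyl propanoate arm on C-14 exo; C-19 ketone)
Conditions: KOt-Bu (0.2 equiv), t-BuOH/THF, 0 °C
Reagents that add atoms: none
Why: Michael addition of the potassium dienolate through its α-carbon C-14 (deconjugative alkylation, which keeps C-12=C-13 in place) on the exo face, the endo face being covered by the cycloheptane and the N-4/C-5/C-6 bridge, so that the quaternary C-14 is set with the propanoate arm exo as in the target.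

Step 19
Reactants: 27 Michael adduct
Product: 29 diol ester (C-19 endo carbinol; free C-25 carbinol), via silyl ether carbinol 28 (not isolated)
Conditions: NaBH4, CeCl3·7H2O, MeOH, 0 to 23 °C; then 2 M aq. HCl, THF, 23 °C
Reagents that add atoms: none
Why: Luche-type borohydride reduction of the cyclopentanone from its open exo face gives the endo carbinol (any exo carbinol lactonises and converges on the same product after step 21), and the acidic work-up cleaves the triethylsilyl ether while the tert-butyldiphenylsilyl ether and the ester stay.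

Step 20
Reactants: 29 diol ester
Product: 30 β-hydroxy ketone (C-25 ketone; C-19 endo carbinol)
Conditions: Dess–Martin periodinane (1.1 equiv), NaHCO3, CH2Cl2, 0 °C
Reagents that add atoms: none
Why: Chemoselective Dess–Martin oxidation: the C-25 carbinol on the exposed pyrrolidine ring should exchange onto iodine far faster than the C-19 carbinol, which is flanked by the quaternary C-14 and C-20 and buried on the endo face, so that the β-hydroxy ketone results.

Step 21
Reactants: 30 β-hydroxy ketone
Product: 33 O-23 tert-butyldiphenylsilyl ether of the target, via keto aldehyde 31 (not isolated), via exo aldol 32 (not isolated)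
Conditions: DBU, toluene, 70 °C
Reagents that add atoms: none
Why: Base-induced retro-aldol/aldol equilibration across C-19–C-20 lets the aldehyde re-add through either face, only the exo alkoxide (cis to the propanoate arm) can close the δ-lactone, so that lactonisation drains the equilibrium and sets C-19 (H endo, where a hydride reagent could hardly deliver it), while the enolisable C-2 settles to the epimer assumed to be the more stable one.

Step 22
Reactants: 33 O-23 tert-butyldiphenylsilyl ether of the target
Product: 34 CNP0180795.1 (target)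
Conditions: HF·pyridine, pyridine, THF, 0 to 23 °C
Reagents that add atoms: none
Why: Fluoride cleavage of the silyl ether under buffered, non-basic conditions frees the C-23 hydroxyl without touching the lactone or epimerising C-2.

**Compound list**

1 | prop-2-en-1-amine (allylamine) | C=CCN | starting material
2 | methyl 2-methylprop-2-enoate | C=C(C)C(=O)OC | starting material
3 | methyl 2-methyl-3-(prop-2-en-1-ylamino)propanoate (racemic) | C=CCNCC(C)C(=O)OC | intermediate
4 | methyl bromoacetate | BrCC(=O)OC | starting material
5 | methyl 3-[(2-methoxy-2-oxoethyl)(prop-2-en-1-yl)amino]-2-methylpropanoate (racemic) | C=CCN(CC(=O)OC)CC(C)C(=O)OC | intermediate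
6 | methyl 4-methyl-3-oxo-1-(prop-2-en-1-yl)pyrrolidine-2-carboxylate (racemic, both centres enolisable) | C=CCN1CC(C)C(=O)C1C(=O)OC | intermediate
7 | 2-methylidenepropane-1,3-diol | C=C(CO)CO | starting material
8 | 2-({[tert-butyl(diphenyl)silyl]oxy}methyl)prop-2-en-1-ol | C=C(CO)CO[Si](c1ccccc1)(c1ccccc1)C(C)(C)C | intermediate
9 | 2-({[tert-butyl(diphenyl)silyl]oxy}methyl)prop-2-en-1-yl methyl carbonate | C=C(COC(=O)OC)CO[Si](c1ccccc1)(c1ccccc1)C(C)(C)C | intermediate
10 | methyl (2R)-2-[2-({[tert-butyl(diphenyl)silyl]oxy}methyl)prop-2-en-1-yl]-4-methyl-3-oxo-1-(prop-2-en-1-yl)pyrrolidine-2-carboxylate (both C-4 epimers) | C=CCN1CC(C)C(=O)[C@]1(CC(=C)CO[Si](c2ccccc2)(c2ccccc2)C(C)(C)C)C(=O)OC | intermediate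
11 | methyl (8aR)-7-({[tert-butyl(diphenyl)silyl]oxy}methyl)-2-methyl-1-oxo-2,3,5,8-tetrahydroindolizine-8a(1H)-carboxylate (both C-2 epimers) | CC1CN2CC=C(CO[Si](c3ccccc3)(c3ccccc3)C(C)(C)C)C[C@]2(C(=O)OC)C1=O | intermediate
12 | methyl (8aR)-7-({[tert-butyl(diphenyl)silyl]oxy}methyl)-1-hydroxy-2-methyl-1,2,3,5,8,8a-hexahydroindolizine-8a-carboxylate (epimers at C-25 and C-2) | CC1CN2CC=C(CO[Si](c3ccccc3)(c3ccccc3)C(C)(C)C)C[C@]2(C(=O)OC)C1O | intermediate
13 | methyl (8aR)-7-({[tert-butyl(diphenyl)silyl]oxy}methyl)-2-methyl-1-[(triethylsilyl)oxy]-1,2,3,5,8,8a-hexahydroindolizine-8a-carboxylate (epimers at C-25 and C-2) | CC1CN2CC=C(CO[Si](c3ccccc3)(c3ccccc3)C(C)(C)C)C[C@]2(C(=O)OC)C1O[Si](CC)(CC)CC | intermediate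
14 | (8aR)-7-({[tert-butyl(diphenyl)silyl]oxy}methyl)-2-methyl-1-[(triethylsilyl)oxy]-1,2,3,5,8,8a-hexahydroindolizine-8a-carbaldehyde (epimers at C-25 and C-2) | CC1CN2CC=C(CO[Si](c3ccccc3)(c3ccccc3)C(C)(C)C)C[C@]2(C=O)C1O[Si](CC)(CC)CC | intermediate
15 | cyclopent-2-en-1-one | O=C1CCC=C1 | starting material
16 | [2-(1,3-dioxan-2-yl)ethyl]magnesium bromide | Br[Mg]CCC1OCCCO1 | starting material
17 | (3R)-3-[2-(1,3-dioxan-2-yl)ethyl]cyclopentan-1-one | O=C1CC[C@@H](CCC2OCCCO2)C1 | intermediate
18 | 3-[(1R)-3-oxocyclopentyl]propanal (keto aldehyde) | O=C1CC[C@@H](CCC=O)C1 | intermediate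
19 | (3aR)-3,3a,4,5-tetrahydropentalen-1(2H)-one | O=C1CC[C@H]2CCC=C12 | intermediate
20 | lithium (3aR)-3,3a,4,5-tetrahydropentalen-1-olate (lithium dienolate) | [Li]OC1=CC[C@H]2CCC=C12 | intermediate
21 | (3aR)-3,3a,4,5-tetrahydropentalen-1-yl trifluoromethanesulfonate | O=S(=O)(OC1=CC[C@H]2CCC=C12)C(F)(F)F | intermediate
22 | C-19 allylic alcohol: indolizidine C-20 and pentalenyl C-14 joined through CH(OH) (both C-19 epimers; epimers at C-25 and C-2) | CC1CN2CC=C(CO[Si](c3ccccc3)(c3ccccc3)C(C)(C)C)C[C@]2(C(O)C3=CC[C@H]4CCC=C34)C1O[Si](CC)(CC)CC | intermediate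
23 | C-19 dienone: the ketone of 22 (epimers at C-25 and C-2) | CC1CN2CC=C(CO[Si](c3ccccc3)(c3ccccc3)C(C)(C)C)C[C@]2(C(=O)C3=CC[C@H]4CCC=C34)C1O[Si](CC)(CC)CC | intermediate
24 | cyclobutane photoadduct: C-19 ketone with cyclobutane C-6/C-7/C-14/C-22; C-5, C-19 and C-21 on one cyclobutane face, C-8, C-13 and C-23 on the other (epimers at C-25 and C-2) | CC1CN2C[C@H]3[C@@H]4C[C@H]5CCC=C5[C@@]46C(=O)[C@@]2(C[C@@]36CO[Si](c7ccccc7)(c7ccccc7)C(C)(C)C)C1O[Si](CC)(CC)CC | intermediate
25 | ring-expanded β,γ-unsaturated C-19 ketone with the cycloheptane closed and H on C-14 exo (epimers at C-25 and C-2) | CC1CN2C[C@H]3CC[C@H]4CCC=C4[C@H]5C(=O)[C@@]2(C[C@@]35CO[Si](c6ccccc6)(c6ccccc6)C(C)(C)C)C1O[Si](CC)(CC)CC | intermediate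
26 | methyl prop-2-enoate (methyl acrylate) | C=CC(=O)OC | starting material
27 | Michael adduct: C-19 ketone with the methyl propanoate arm exo on C-14 (epimers at C-25 and C-2) | CC1CN2C[C@H]3CC[C@H]4CCC=C4[C@@]5(CCC(=O)OC)C(=O)[C@@]2(C[C@@]35CO[Si](c6ccccc6)(c6ccccc6)C(C)(C)C)C1O[Si](CC)(CC)CC | intermediate
28 | C-19 endo carbinol with the C-25 triethylsilyl ether still in place (epimers at C-25 and C-2) | CC1CN2C[C@H]3CC[C@H]4CCC=C4[C@@]5(CCC(=O)OC)[C@@H](O)[C@@]2(C[C@@]35CO[Si](c6ccccc6)(c6ccccc6)C(C)(C)C)C1O[Si](CC)(CC)CC | intermediate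
29 | diol ester: C-19 endo carbinol and free C-25 carbinol (epimers at C-25 and C-2) | CC1CN2C[C@H]3CC[C@H]4CCC=C4[C@@]5(CCC(=O)OC)[C@@H](O)[C@@]2(C[C@@]35CO[Si](c6ccccc6)(c6ccccc6)C(C)(C)C)C1O | intermediate
30 | β-hydroxy ketone: C-25 ketone and C-19 endo carbinol (C-2 epimers) | CC1CN2C[C@H]3CC[C@H]4CCC=C4[C@@]5(CCC(=O)OC)[C@@H](O)[C@@]2(C[C@@]35CO[Si](c6ccccc6)(c6ccccc6)C(C)(C)C)C1=O | intermediate
31 | ring-opened keto aldehyde: C-19 aldehyde on C-14 and C-20–H indolizidin-1-one (C-20 and C-2 enolisable) | CC1CN2C[C@H]3CC[C@H]4CCC=C4[C@@](CCC(=O)OC)(C=O)[C@@]3(CO[Si](c5ccccc5)(c5ccccc5)C(C)(C)C)CC2C1=O | intermediate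
32 | exo aldol: C-25 ketone and C-19 exo carbinol (C-2 epimers) | CC1CN2C[C@H]3CC[C@H]4CCC=C4[C@@]5(CCC(=O)OC)[C@H](O)[C@@]2(C[C@@]35CO[Si](c6ccccc6)(c6ccccc6)C(C)(C)C)C1=O | intermediate
33 | O-23 tert-butyldiphenylsilyl ether of the target | C[C@@H]1CN2C[C@H]3CC[C@H]4CCC=C4[C@@]45CCC(=O)O[C@@H]4[C@@]2(C[C@@]35CO[Si](c6ccccc6)(c6ccccc6)C(C)(C)C)C1=O | intermediate
34 | CNP0180795.1, (2R,6S,9R,14R,19S,20S,22R) in the locants used here | C[C@@H]1CN2C[C@H]3CC[C@H]4CCC=C4[C@@]45CCC(=O)O[C@@H]4[C@@]2(C[C@@]35CO)C1=O | target

**Count**

Total steps: 22. Longest linear sequence: 17 steps (steps 1 to 3, 6 to 10 and 14 to 22).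

**Three steps most likely to fail**

Step 16. The triplet may close in the crossed sense (first bond from C-14 to C-6), may decay or react through the diene part of the chromophore, or may close too slowly because the adduct forces the piperidine into a boat. The fallback sets out from 22 and returns at 24. The allylic alcohol 22, with N-4 protonated, would be irradiated at 254 nm in Et2O with (CuOTf)2·C6H6. The two alkenes C-7=C-14 and C-6=C-22 are then held on monovalent copper, and the copper-templated [2+2] of such a 1,6-diene closes in the straight sense without an enone triplet, giving the cyclobutane carbinol F1. Oxidation of F1 with Dess–Martin periodinane would give 24.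

Step 17. The ketyl may expel N-4 from C-20 (reductive C–N cleavage next to the ketone) in place of opening the cyclobutane, or the product ketone may be reduced further. The fallback sets out from 24 and returns at 25. Me3SiI in CH2Cl2 at −40 °C would silylate the ketone oxygen, iodide would open the activated cyclobutane by attack at C-7 (polar homoconjugate opening), and aqueous work-up would give the 7-iodo ketone F2. Bu3SnH with azobisisobutyronitrile in toluene at 80 °C would then remove the iodine and give 25.

Step 18. Carbon–carbon bond formation at the congested C-14 may fail or revert (retro-Michael), or the dienolate may react through C-12. The fallback sets out from 25 and returns at 27. NaN(SiMe3)2 and allyl chloroformate would give the allyl dienol carbonate F3. Pd(PPh3)4 in THF would ionise it, and the ion pair would recombine at C-14 (decarboxylative allylic alkylation) to the C-14 allyl ketone F4. 9-Borabicyclo[3.3.1]nonane followed by NaBO3·4H2O would give the primary alcohol F5. Oxidation with 2,2,6,6-tetramethylpiperidin-1-oxyl and PhI(OAc)2 followed by NaClO2 would give the carboxylic acid F6, and Me3SiCHN2 in MeOH would give 27.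

**Further compounds**

F1 | step 16 | cyclobutane carbinol: the C-19 alcohol corresponding to 24 (C-19 epimers) | CC1CN2C[C@H]3[C@@H]4C[C@H]5CCC=C5[C@@]46C(O)[C@@]2(C[C@@]36CO[Si](c7ccccc7)(c7ccccc7)C(C)(C)C)C1O[Si](CC)(CC)CC
F2 | step 17 | 7-iodo ketone: 25 bearing iodine on C-7 | CC1CN2C[C@H]3[C@H](I)C[C@H]4CCC=C4[C@H]5C(=O)[C@@]2(C[C@@]35CO[Si](c6ccccc6)(c6ccccc6)C(C)(C)C)C1O[Si](CC)(CC)CC
F3 | step 18 | allyl dienol carbonate of 25 (O-allyloxycarbonyl enol at C-19, C-14=C-19) | CC1CN2C[C@H]3CC[C@H]4CCC=C4C5=C(OC(=O)OCC=C)[C@@]2(C[C@@]35CO[Si](c6ccccc6)(c6ccccc6)C(C)(C)C)C1O[Si](CC)(CC)CC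
F4 | step 18 | C-14 allyl ketone (allyl exo) | CC1CN2C[C@H]3CC[C@H]4CCC=C4[C@@]5(CC=C)C(=O)[C@@]2(C[C@@]35CO[Si](c6ccccc6)(c6ccccc6)C(C)(C)C)C1O[Si](CC)(CC)CC
F5 | step 18 | C-14 3-hydroxypropyl ketone | CC1CN2C[C@H]3CC[C@H]4CCC=C4[C@@]5(CCCO)C(=O)[C@@]2(C[C@@]35CO[Si](c6ccccc6)(c6ccccc6)C(C)(C)C)C1O[Si](CC)(CC)CC
F6 | step 18 | C-14 propanoic acid ketone | CC1CN2C[C@H]3CC[C@H]4CCC=C4[C@@]5(CCC(=O)O)C(=O)[C@@]2(C[C@@]35CO[Si](c6ccccc6)(c6ccccc6)C(C)(C)C)C1O[Si](CC)(CC)CC
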